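Late in a run the enzyme still works, but ever more slowly, so we should reckon the sum of its work over the whole run.

the same everywhere: enzyme 0.032 mol%
- north-west: substrate 0.10 M; one stirred flow tank at steady state, fed with the mixture as stated, mean residence time 40 h
- south-east: substrate 0.10 M (fed, over 20.0 h); a stirred flask in which substrate is dosed at a steady rate over 20.0 h without added volume, worked up at 40 h; time 40 h
- east: substrate 0.10 M; everything together in a closed stirred flask, run for 40 h; time 40 h

    2 substrate → self-condensation product (k1 = 0.0926 M⁻¹ h⁻¹)
    substrate + enzyme → target + enzyme, rate k2*[substrate]*[enzyme]/(1 + ([substrate]/Km2)) (Km2 = 15.5 mM, k2 = 30300 M⁻¹ h⁻¹)
    2 enzyme → spent catalyst (k3 = 4670 M⁻¹ h⁻¹)

- order of the set-ups by the amount of target at the outlet or at the end, in percent of the substrate put in, highest first (north-west / south-east / east)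
- amount of target at the outlet or at the end, in percent of the substrate put in, north-west
- amount of target at the outlet or at the end, in percent of the substrate put in, south-east
- amount of target at the outlet or at the end, in percent of the substrate put in, east

- in percentages every species weighs as the substrate in it: one self-condensation product counts as two
- a step written with two of one species runs at k times the square of its concentration and takes two of it each time
- the stated concentrations are those of everything mixed, before any reaction; amounts are the same in each set-up
- the feed brings no volume worth counting
- run time (south-east): 40 h

We count in fractions of the charge and build up the east flask. With the main step alone and an enzyme that lasts, substrate at 0.10 M stands well above 15.5 mM, so the enzyme is close to saturation and runs near full speed, 0.150 h⁻¹ of the charge. That clears the charge in 6.67 h, far less than the run.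

Now the enzyme destroys itself. Its first half-life is 3.35 h, shorter than that clearing time. Summing its falling speed over the run gives the enzyme budget: the charges it can turn over at full speed, which is full speed times half-life times the logarithm of one plus time over half-life. Here that is 1.29 charges.

The budget is not wholly usable: by the rate law, the step falls below full speed as substrate thins. The budget must pay the part of the charge used plus 0.155 times the logarithm of one over the remainder. Bracketing that remainder gives 15.6% and 5.70%, and we take the middle, 10.6%.

Last comes self-condensation, which at the start of the east flask, with the whole charge and fresh enzyme, takes 0.142 of substrate for each unit the enzyme takes. Guessing half of that as the average over the run, we get 83.0% for east.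

In the north-west tank, enzyme holds steady at 25.0% of its feed, so the budget is 1.51 charges, paid at the speed the tank's substrate allows. Leaving self-condensation out, that gives 81.6%. In the south-east flask, taking the enzyme as present from the start, 75.8% of the budget has passed when dosing ends, a period in which the substrate is still arriving, so we place this flask last.

The forecast gives east > north-west > south-east, with 85.7% for east, 80.1% for north-west and 66.3% for south-east, noting that “The enzyme decays while substrate is still arriving”. Our east figure stands below the forecast's.

The simulation gives east > north-west > south-east, with 85.9%, 80.1% and 66.3% in that same east, north-west, south-east listing. In the south-east flask, target stood at 44.4% after 20.0 h and 66.3% after 40.0 h. That gain of 22 percentage points is less than the budget remaining after dosing, 31.2% of the charge.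

In the neighbour flask, dosed like south-east with 0.25 M of substrate at the same loading, the half-life is 1.34 h and the budget 0.690 charges, below one, so our reckoning puts target under that share. The computed flask gives 43.5% target, with 29.9% of the substrate left.

The constants used here stand for no real mixture; the run is a simulation.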